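The target is made from starting material on the catalyst and lost on that same catalyst, so a larger charge at a fixed 5 mol% loading speeds both. We want to know how much target stands at the end of the run.

in all of them: catalyst 5 mol%; time 1.0 min
- ochre: starting material 0.20 M
- grey: starting material 0.30 M
- green: starting material 0.50 M
- amber: starting material 0.60 M

    starting material + catalyst ⇌ target + catalyst, rate k1*[starting material]*[catalyst] forward; the back reaction follows from the equilibrium constant (K1 = 1.5, k1 = 1.3 M⁻¹ s⁻¹)
    starting material ⇌ isomer of the product A (K2 = 13, k2 = 0.027 s⁻¹)
    catalyst + target → catalyst + over-reaction product (k3 = 2.2 M⁻¹ s⁻¹)
    starting material ⇌ isomer of the product B (K4 = 3.6, k4 = 0.019 s⁻¹)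

- [target] at the end for ochre, grey, green, amber, in this order
- how the row runs (rises, then falls / falls all the way / hardly changes / falls, then rises / rises all the way)

- "hardly changes" means that all values lie within two and a half points (for a concentration: within two and a half percent of the largest)
- run time (ochre): 1.0 min

By hand, we take the **standing ratio** ρ: the [target]/[starting material] at which making target equals its return plus its over-reaction (a quasi-steady state). Each of these rates carries [catalyst], which cancels, so ρ is the forward constant divided by the sum of the over-reaction constant and the return constant, 0.424.

With the starting material held fixed, the target relaxes towards ρ with half-life ln(2)/([catalyst] × that sum). That is 0.377 min in ochre and 0.126 min in amber. The run therefore holds 2.65 half-lives in ochre and 7.96 in amber, and amber should end nearer ρ. We stop at the ratio and commit to no values for the row, for [target] at the end is that ratio times the starting material left, which this reckoning does not give.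

The forecast gives 0.015 M, 0.021 M, 0.018 M and 0.016 M, a row that rises, then falls, on the ground that “the target has passed its peak at high loading”.

The flask gives 0.0146 M, 0.0182 M, 0.0186 M and 0.0175 M, which also rises, then falls, but the largest value stands in green, not grey.

In the ochre flask, target is made 2.95 times as fast as it is used up at 0.195 min, but that ratio is down to 0.241 at 1.00 min. At that time ochre's target-to-starting-material ratio is 0.931, still above ρ, and amber's is lower at 0.688. At 10.0 min, ochre's ratio reads 0.432, close to ρ. In the amber flask at 10.0 min, ρ times the 1.19 % of starting material left gives 0.505 % of the charge as target, and the flask holds 0.513 %.

Its constants were drawn at random within sensible limits; the rest is arithmetic.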